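# Proposed total synthesis of bisoflavolin N

## Retrosynthetic overview

1. Target 14 ⇒ dibenzo-1,3,2-dioxasilepine 12: the two phenolic O-4' atoms are bridged by a temporary tBu2Si group and the four A-ring hydroxyls are pivalates (removed with fluoride, then methoxide).
2. 12 ⇒ bis(aryloxy)silane 11 by cutting the C-3'–C-3''' bond between the two B rings; forward, this is an anodic intramolecular dehydrogenative aryl–aryl coupling of two C–H bonds, with no halide or boron on either half.
3. Enabling feature: in each half the B ring (the 4-hydroxyphenyl on chromone C-3) has its phenolic O-4' directly beside the carbon to be joined (C-3') and its para position blocked by chromone C-3. Tying the two O-4' atoms to one silicon puts the two C-3' carbons 1,7 to each other, and acylating O-5 and O-7 switches off the phloroglucinol-type A rings.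
4. 11 ⇒ hydrosilane 6 (8-chloro half) + phenol 9 (genistein half). Both come from genistein 1 by 4'-O-selective silylation of the dianion and pivaloylation; chlorine enters at C-8 of tri-O-methylgenistein 2.
5. Ring order: all six rings of the target arrive preformed with genistein. The only ring formed is the temporary seven-membered dioxasilepine (step 9), opened again in step 10.

Key step: step 9

Remark on the chemistry: the target has no stereocentre, and its biaryl axis carries only two ortho substituents (the two hydroxyls), so it should rotate freely. The target is therefore treated as a single achiral compound and no stereocontrol is needed.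

## Route

Step 1
Reactants: 1 genistein
Product: 2 4',5,7-tri-O-methylgenistein
Conditions: Me2SO4 (5 equiv), K2CO3, acetone, reflux
Reagents that add atoms: dimethyl sulfate COS(=O)(=O)OC
Why: Williamson O-methylation of all three phenols; excess reagent and prolonged reflux should also alkylate the chelated 5-OH.

Step 2
Reactants: 2 4',5,7-tri-O-methylgenistein
Product: 3 8-chloro-4',5,7-tri-O-methylgenistein
Conditions: NCS (1.05 equiv), DMF, 40 °C, dark
Reagents that add atoms: N-chlorosuccinimide O=C1CCC(=O)N1Cl
Why: Electrophilic aromatic chlorination; C-8 (para to 5-OMe, ortho to 7-OMe, flanked on one side only by the ring oxygen) is the position at which 5,7-dialkoxy(iso)flavones are halogenated by N-halosuccinimides, while C-6 lies between two methoxy groups and the anisole-type B ring is far less activated.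

Step 3
Reactants: 3 8-chloro-4',5,7-tri-O-methylgenistein
Product: 4 8-chlorogenistein
Conditions: BBr3 (8 equiv), CH2Cl2, −78 °C → rt; MeOH, H2O
Reagents that add atoms: none
Why: Lewis-acid cleavage of the three aryl methyl ethers, which the chromone and the aryl chloride should tolerate.

Step 4
Reactants: 4 8-chlorogenistein
Product: 5 8-chloro-4'-O-(di-tert-butylsilyl)genistein
Conditions: t-BuOK (2.05 equiv), DMF, −20 °C; tBu2Si(H)Cl (1.05 equiv), −20 → 0 °C; aq. NH4Cl
Reagents that add atoms: di-tert-butylchlorosilane CC(C)(C)[SiH](Cl)C(C)(C)C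
Why: O-silylation of the isoflavone dianion; the 4'-phenoxide is its most basic and nucleophilic oxygen, the 7-oxide is a vinylogous carboxylate further damped by the flanking chlorine, and the chelated 5-OH stays protonated (regioselective 4'-O-functionalisation of isoflavone dianions).

Step 5
Reactants: 5 8-chloro-4'-O-(di-tert-butylsilyl)genistein
Product: 6 8-chloro-4'-O-(di-tert-butylsilyl)-5,7-di-O-pivaloylgenistein
Conditions: PivCl (3 equiv), Et3N, DMAP (0.2 equiv), CH2Cl2, 0 °C → rt
Reagents that add atoms: pivaloyl chloride CC(C)(C)C(Cl)=O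
Why: DMAP-catalysed acylation of both A-ring phenols, including the chelated 5-OH; the hindered aryloxy hydrosilane should be inert.

Step 6
Reactants: 1 genistein
Product: 7 4'-O-TBS-genistein
Conditions: t-BuOK (2.05 equiv), DMF, −20 °C; TBSCl (1.05 equiv), −20 → 0 °C; aq. NH4Cl
Reagents that add atoms: tert-butyldimethylsilyl chloride CC(C)(C)[Si](C)(C)Cl
Why: The same dianion O-silylation as in step 4, placing the silyl group on the more nucleophilic 4'-phenoxide.

Step 7
Reactants: 7 4'-O-TBS-genistein
Product: 9 5,7-di-O-pivaloylgenistein, via 4'-O-TBS-5,7-di-O-pivaloylgenistein 8 (not isolated)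
Conditions: PivCl (3 equiv), Et3N, DMAP, CH2Cl2, 0 °C → rt; MeOH quench; then HF·pyridine, THF, 0 °C → rt
Reagents that add atoms: pivaloyl chloride CC(C)(C)C(Cl)=O
Why: DMAP-catalysed acylation of the two A-ring phenols followed in the same flask by fluoride cleavage of the aryl silyl ether, which should leave the pivalates untouched and free only the 4'-OH.

Step 8
Reactants: 6 8-chloro-4'-O-(di-tert-butylsilyl)-5,7-di-O-pivaloylgenistein; 9 5,7-di-O-pivaloylgenistein
Product: 11 di-tert-butylsilylene-bridged bis(4'-O-aryl) ether of the two halves, via bromosilane 10 (not isolated)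
Conditions: NBS (1.05 equiv), CH2Cl2, 0 °C → rt, dark; then 9 (1.0 equiv), imidazole (3 equiv), DMF, rt → 40 °C
Reagents that add atoms: N-bromosuccinimide O=C1CCC(=O)N1Br (its bromine stands only in intermediate 10)
Why: Bromination of the Si–H bond gives an aryloxy(di-tert-butyl)silyl bromide that silylates the only free phenol of 9 under imidazole activation, so the unsymmetrical bis(aryloxy)silane forms without statistical scrambling; the pivalates make both A rings inert to NBS.

Step 9
Reactants: 11 di-tert-butylsilylene-bridged bis(4'-O-aryl) ether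
Product: 12 6,6-di-tert-butyldibenzo[d,f][1,3,2]dioxasilepine carrying the 5,7-bis(pivaloyloxy)-4-oxochromen-3-yl group at C-2 and the 8-chloro-5,7-bis(pivaloyloxy)-4-oxochromen-3-yl group at C-10
Conditions: BDD anode, Pt cathode, undivided cell, constant current 2 mA cm−2, 2.2 F mol−1, Bu3MeN O3SOMe (0.1 M), HFIP–CH2Cl2 4:1, 5 mM, rt
Reagents that add atoms: none
Why: Proposed new method: one-electron oxidation of one of the two para-blocked aryloxy rings at the anode in HFIP should give an arene radical cation that is attacked at its free ortho carbon by the ortho carbon of the second aryloxy ring held on the same silicon atom, and a second oxidation with loss of two protons (reduced to H2 at the Pt cathode, which should outrun reduction of the chromone carbonyls) rearomatises both rings. The closest known reaction types are the anodic intramolecular dehydrogenative aryl–aryl coupling of tethered alkoxyarenes to bridged biaryls and the anodic ortho-coupling of phenols with silyl-protected phenols in HFIP, while the same di-tert-butylsilylene-bridged ring is known to close by Pd-catalysed C–H arylation of ortho-bromo analogues. The only ring closed is the temporary seven-membered 1,3,2-dioxasilepine, formed by ortho–ortho aryl–aryl closure (7-endo with respect to the oxidised ring), and no stereocentre is created because the biaryl axis bears only the two oxygen substituents in its ortho positions. The step needs cross- over homo-coupling, which the 1:1 silicon tether and the high dilution secure, and B-ring over A-ring reactivity, which the four pivalates secure by making both A rings electron-poor and non-nucleophilic. Positional selectivity is fixed by the substrate, since the para positions of both aryloxy rings are blocked by chromone C-3 and the two ortho C–H positions of each ring are equivalent. Limiting the charge to about 2 F mol−1 in the radical-cation-stabilising solvent should hold back over-oxidation of 12.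

Step 10
Reactants: 12 silylene-bridged biaryl tetrapivalate
Product: 14 bisoflavolin N, via biphenol tetrapivalate 13 (not isolated)
Conditions: TBAF (2.5 equiv), THF, 0 °C → rt; then NaOMe (excess), MeOH, rt, argon; aq. HCl
Reagents that add atoms: none
Why: Fluoride cleaves both aryl–O–Si bonds of the bridge, and methoxide transesterification then removes the four aryl pivalates, conditions under which the isoflavone rings and the aryl chloride should survive.

## Compound list

1 | genistein (5,7-dihydroxy-3-(4-hydroxyphenyl)chromen-4-one) | O=c1c(-c2ccc(O)cc2)coc2cc(O)cc(O)c12 | starting material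
2 | 4',5,7-tri-O-methylgenistein (5,7-dimethoxy-3-(4-methoxyphenyl)chromen-4-one) | COc1ccc(-c2coc3cc(OC)cc(OC)c3c2=O)cc1 | intermediate
3 | 8-chloro-4',5,7-tri-O-methylgenistein | COc1ccc(-c2coc3c(Cl)c(OC)cc(OC)c3c2=O)cc1 | intermediate
4 | 8-chlorogenistein | O=c1c(-c2ccc(O)cc2)coc2c(Cl)c(O)cc(O)c12 | intermediate
5 | 8-chloro-4'-O-(di-tert-butylsilyl)genistein (Si–H) | CC(C)(C)[SiH](Oc1ccc(-c2coc3c(Cl)c(O)cc(O)c3c2=O)cc1)C(C)(C)C | intermediate
6 | 8-chloro-4'-O-(di-tert-butylsilyl)-5,7-di-O-pivaloylgenistein (Si–H) | CC(C)(C)[SiH](Oc1ccc(-c2coc3c(Cl)c(OC(=O)C(C)(C)C)cc(OC(=O)C(C)(C)C)c3c2=O)cc1)C(C)(C)C | intermediate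
7 | 4'-O-TBS-genistein | CC(C)(C)[Si](C)(C)Oc1ccc(-c2coc3cc(O)cc(O)c3c2=O)cc1 | intermediate
8 | 4'-O-TBS-5,7-di-O-pivaloylgenistein | CC(C)(C)[Si](C)(C)Oc1ccc(-c2coc3cc(OC(=O)C(C)(C)C)cc(OC(=O)C(C)(C)C)c3c2=O)cc1 | intermediate (not isolated)
9 | 5,7-di-O-pivaloylgenistein (free 4'-OH) | CC(C)(C)C(=O)Oc1cc(OC(=O)C(C)(C)C)c2c(=O)c(-c3ccc(O)cc3)coc2c1 | intermediate
10 | aryloxy(bromo)di-tert-butylsilane derived from 6 | CC(C)(C)[Si](Br)(Oc1ccc(-c2coc3c(Cl)c(OC(=O)C(C)(C)C)cc(OC(=O)C(C)(C)C)c3c2=O)cc1)C(C)(C)C | intermediate (not isolated)
11 | di-tert-butylsilane bearing the 4'-oxygens of 5,7-di-O-pivaloylgenistein and of 8-chloro-5,7-di-O-pivaloylgenistein | CC(C)(C)[Si](Oc1ccc(-c2coc3cc(OC(=O)C(C)(C)C)cc(OC(=O)C(C)(C)C)c3c2=O)cc1)(Oc1ccc(-c2coc3c(Cl)c(OC(=O)C(C)(C)C)cc(OC(=O)C(C)(C)C)c3c2=O)cc1)C(C)(C)C | intermediate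
12 | 6,6-di-tert-butyldibenzo[d,f][1,3,2]dioxasilepine with the two pivaloylated chromon-3-yl groups at C-2 and C-10 | CC(C)(C)[Si]1(C(C)(C)C)Oc2ccc(-c3coc4cc(OC(=O)C(C)(C)C)cc(OC(=O)C(C)(C)C)c4c3=O)cc2-c2cc(-c3coc4c(Cl)c(OC(=O)C(C)(C)C)cc(OC(=O)C(C)(C)C)c4c3=O)ccc2O1 | intermediate
13 | 3',3'''-linked biphenol 5,7,5'',7''-tetrapivalate | CC(C)(C)C(=O)Oc1cc(OC(=O)C(C)(C)C)c2c(=O)c(-c3ccc(O)c(-c4cc(-c5coc6c(Cl)c(OC(=O)C(C)(C)C)cc(OC(=O)C(C)(C)C)c6c5=O)ccc4O)c3)coc2c1 | intermediate (not isolated)
14 | bisoflavolin N | O=c1c(-c2ccc(O)c(-c3cc(-c4coc5c(Cl)c(O)cc(O)c5c4=O)ccc3O)c2)coc2cc(O)cc(O)c12 | target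

## Step count

Total step count: 10. Longest linear sequence: 8 steps (1, 2, 3, 4, 5, 8, 9, 10).

## Steps most likely to fail

**Step 9 (proposed new method).** The oxidation may occur unselectively or go on to over-oxidise the more conjugated biaryl product. The Si–O bonds of the radical cation may be solvolysed, or intermolecular coupling may give oligomers.

The fallback replaces the dehydrogenative coupling by a Pd-catalysed C–H arylation on the same tether, which is known chemistry. It sets out from 9 (and from 6 for the silyl partner). Ortho-bromination of the free phenol of 9 (NBS, 1.0 equiv, MeCN, 0 °C; the pivaloylated A ring is inert) should give 3'-bromo-5,7-di-O-pivaloylgenistein F1. Silylation of F1 with bromosilane 10, made from 6 exactly as in step 8 (imidazole, DMF), should give the bromo-substituted bis(aryloxy)silane F2. Intramolecular direct arylation (Pd(OAc)2, PCy3·HBF4, K2CO3, PivOH, toluene, 110 °C) should then proceed by oxidative addition into the C–Br bond, which is favoured over the hindered C-8 chloride, and concerted metalation–deprotonation at the ortho C–H of the other aryloxy ring. This closes the same seven-membered ring and comes back to the route at 12.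

**Step 2.** Positional selectivity between C-8 and C-6 may be poor, and chlorination may run on to the 6,8-dichloride or touch the B ring.

The fallback sets out from 2 and changes the electrophile and the way chlorine is introduced. Iodination (NIS, cat. TFA, MeCN, rt) uses a bulkier electrophile, which should discriminate more strongly against the doubly flanked C-6 and stop at the mono-halide, giving 8-iodo-4',5,7-tri-O-methylgenistein F3. Copper-mediated halogen exchange (CuCl, 4 equiv, DMF, 140 °C, aromatic Finkelstein reaction) should then convert F3 into the chloride, coming back to the route at 3.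

**Step 8.** Bromination of the Si–H bond may be incomplete or accompanied by hydrolysis of the bromosilane to the silanol. The second silylation at the very hindered silicon may also stall.

The fallback sets out from 9 and 6 and builds the bridge from the silicon bis-electrophile instead of the hydrosilane. Fluoride cleavage of the hydrosilyl ether of 6 (HF·pyridine, THF) should give 8-chloro-5,7-di-O-pivaloylgenistein F4. Slow addition of 9 to di-tert-butylsilyl bis(trifluoromethanesulfonate) (1.05 equiv, 2,6-lutidine, CH2Cl2, −78 °C) should stop at the aryloxy(di-tert-butyl)silyl triflate F5, because the second displacement is much slower. Addition of F4 with more 2,6-lutidine at 0 °C → rt should then displace the remaining triflate and come back to the route at 11.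

## Further compounds

F1 | step 9 | 3'-bromo-5,7-di-O-pivaloylgenistein | CC(C)(C)C(=O)Oc1cc(OC(=O)C(C)(C)C)c2c(=O)c(-c3ccc(O)c(Br)c3)coc2c1
F2 | step 9 | di-tert-butylsilane bearing the 4'-oxygens of 3'-bromo-5,7-di-O-pivaloylgenistein and of 8-chloro-5,7-di-O-pivaloylgenistein | CC(C)(C)[Si](Oc1ccc(-c2coc3cc(OC(=O)C(C)(C)C)cc(OC(=O)C(C)(C)C)c3c2=O)cc1Br)(Oc1ccc(-c2coc3c(Cl)c(OC(=O)C(C)(C)C)cc(OC(=O)C(C)(C)C)c3c2=O)cc1)C(C)(C)C
F3 | step 2 | 8-iodo-4',5,7-tri-O-methylgenistein | COc1ccc(-c2coc3c(I)c(OC)cc(OC)c3c2=O)cc1
F4 | step 8 | 8-chloro-5,7-di-O-pivaloylgenistein (free 4'-OH) | CC(C)(C)C(=O)Oc1cc(OC(=O)C(C)(C)C)c2c(=O)c(-c3ccc(O)cc3)coc2c1Cl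
F5 | step 8 | di-tert-butyl(4'-O-aryl)silyl triflate of 5,7-di-O-pivaloylgenistein | CC(C)(C)[Si](OS(=O)(=O)C(F)(F)F)(Oc1ccc(-c2coc3cc(OC(=O)C(C)(C)C)cc(OC(=O)C(C)(C)C)c3c2=O)cc1)C(C)(C)C
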